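**Plan**

1. Numbering is that of 3,7-dioxabicyclo[3.3.0]octane: C1 bears OAc, C2 the guaiacyl ring, C6 the veratryl ring. Late cuts: the phenol is masked as its acetate; C6–aryl is cut (Friedel–Crafts on a lactol, C6 being a former lactone carbonyl); the C1 acetate is traced back to an acetyl and then a formyl group (Baeyer–Villiger); ring B is cut at C1–C8 and O7–C6 (formaldehyde aldol, lactonisation onto a C5 ester).
2. Ring A is cut at O3–C2 and C4–C5. C2 is benzylic (donor), C5 can carry a malonate (acceptor), and the two are 1,3-related across C1, while O3–C4 is one molecule of formaldehyde. Ring A is therefore the (3+2) adduct of formaldehyde with a donor–acceptor cyclopropane built from C2, C1 and C5.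
3. Forward: organocatalytic cyclopropanation (C5–C2 and C5–C1), (3+2) annulation with formaldehyde (ring A), a second formaldehyde at C1 with lactonisation (ring B), then removal of the helper ester, CHO → COCH3 → OAc, lactone → lactol → aryl, and release of the phenol.
4. Stereochemistry: C2 is set by the prolinol catalyst and relayed with inversion through the cyclopropane C2–C5 bond, a bond absent from the target and cleaved in the key step. C1 follows from aldol attack anti to the C2 aryl group and is kept by the retentive Baeyer–Villiger step. C5 is fixed by the cis ring fusion, C6 by arylation on the convex face.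

Key step: step 3

Assumption: the (R)-prolinol catalyst is taken to shield the iminium face in the mirror-image sense of its (S)-enantiomer, so that it gives the (2R,3S)-cyclopropane 4; compounds 1, 3 and 14 are purchased.

**Route**

Step 1
Reactants: 1 dibenzyl malonate
Product: 2 dibenzyl 2-bromomalonate
Conditions: Br2 (1.0 equiv), CH2Cl2, 0 °C to rt
Reagents that add atoms: bromine, BrBr
Why: Electrophilic α-bromination of the malonate through its enol should stop at the monobromide with one equivalent of bromine.

Step 2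
Reactants: 2 dibenzyl 2-bromomalonate; 3 (E)-3-(4-acetoxy-3-methoxyphenyl)prop-2-enal
Product: 4 dibenzyl (2R,3S)-2-(4-acetoxy-3-methoxyphenyl)-3-formylcyclopropane-1,1-dicarboxylate (aryl and formyl trans)
Conditions: (R)-α,α-diphenylprolinol trimethylsilyl ether (20 mol%), 2,6-lutidine (1.1 equiv), CH2Cl2, 0 °C to rt
Reagents that add atoms: none
Why: Organocatalytic Michael-initiated ring closure (iminium, then enamine activation): the bromomalonate should add to the face of the iminium ion of 3 left open by the diphenyl(silyloxy)methyl group, and the enamine then displaces bromide, which sets C2 (R) and C3 (S) with aryl and formyl trans.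

Step 3
Reactants: 4 dibenzyl (2R,3S)-2-(4-acetoxy-3-methoxyphenyl)-3-formylcyclopropane-1,1-dicarboxylate
Product: 5 dibenzyl (4R,5S)-5-(4-acetoxy-3-methoxyphenyl)-4-formyloxolane-3,3-dicarboxylate (aryl and formyl cis)
Conditions: paraformaldehyde (5 equiv), Sn(OTf)2 (10 mol%), 4 Å MS, CH2Cl2, rt to 40 °C
Reagents that add atoms: formaldehyde (from paraformaldehyde), C=O
Why: Sn(OTf)2 binds the geminal diester of 4 and polarises the ring bond between the diester carbon and the benzylic carbon; the oxygen of formaldehyde attacks the benzylic carbon from the side opposite to the departing malonate carbon, and the resulting malonate enolate closes on the carbon of the O-alkylated formaldehyde oxocarbenium ion, so that the O–C(aryl) and CH2–C bonds form in one operation. The closest known reaction type is the Lewis acid catalysed (3+2) annulation of 2-arylcyclopropane-1,1-diesters with aldehydes, which runs with inversion at the donor carbon. The only ring closed is the oxolane (later ring A), by a formal (3+2) union whose last event is a 5-endo-trig capture of the oxocarbenium carbon by the enolate carbon. The benzylic carbon is the only stereocentre that changes: it should be inverted stereospecifically, so its configuration in 5 follows from the cyclopropane, and the 4-acetoxy group (in place of a free or alkylated phenol) keeps the aryl ring a weak enough donor that this carbon does not ionise and racemise; the formyl-bearing carbon is untouched and its configuration is erased in step 4 in any case. The step needs cleavage of the bond between the aryl-bearing and the diester-bearing carbons and not of a bond to the formyl-bearing carbon, which the bidentate binding of the diester and the aryl donor should secure; it also needs formaldehyde, not the formyl group of a second molecule of 4, as the partner, which the excess of formaldehyde and the hindered, electron-poor nature of that formyl group should secure.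

Step 4
Reactants: 5 dibenzyl (4R,5S)-5-(4-acetoxy-3-methoxyphenyl)-4-formyloxolane-3,3-dicarboxylate
Product: 7 benzyl (1S,2R,5R)-2-(4-acetoxy-3-methoxyphenyl)-1-formyl-6-oxo-3,7-dioxabicyclo[3.3.0]octane-5-carboxylate (cis-fused, aryl exo), via the aldol adduct 6 (not isolated)
Conditions: paraformaldehyde (3 equiv), DBU (0.2 equiv), THF, 0 °C to rt
Reagents that add atoms: formaldehyde (from paraformaldehyde), C=O
Why: Aldol reaction of the aldehyde enolate with formaldehyde followed by lactonisation: the enolate carbon is planar, formaldehyde should add anti to the neighbouring aryl group (new quaternary centre C1), and the hydroxymethyl group closes ring B onto the cis benzyl ester, so the fusion is cis and the aryl group ends exo and cis to the formyl group.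

Step 5
Reactants: 7 benzyl (1S,2R,5R)-2-(4-acetoxy-3-methoxyphenyl)-1-formyl-6-oxo-3,7-dioxabicyclo[3.3.0]octane-5-carboxylate
Product: 9 4-[(1S,2R,5R)-1-formyl-6-oxo-3,7-dioxabicyclo[3.3.0]octan-2-yl]-2-methoxyphenyl acetate, via the α-carboxy lactone 8 (not isolated)
Conditions: H2 (1 atm), Pd/C, EtOAc, rt; filter; toluene, 110 °C
Reagents that add atoms: none
Why: Hydrogenolysis of the benzyl ester and thermal decarboxylation of the α-carboxy lactone through its enol remove the helper ester without a free enolate, and protonation at C5 can only give the cis-fused bicycle.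

Step 6
Reactants: 9 4-[(1S,2R,5R)-1-formyl-6-oxo-3,7-dioxabicyclo[3.3.0]octan-2-yl]-2-methoxyphenyl acetate
Product: 10 4-[(1R,2R,5R)-1-(1-hydroxyethyl)-6-oxo-3,7-dioxabicyclo[3.3.0]octan-2-yl]-2-methoxyphenyl acetate (both carbinol epimers)
Conditions: MeTi(OiPr)3 (1.5 equiv), THF, −40 to 0 °C; aq. NH4Cl
Reagents that add atoms: methyltitanium triisopropoxide, C[Ti](OC(C)C)(OC(C)C)OC(C)C
Why: Chemoselective carbonyl addition: methyltitanium reagents add to aldehydes and leave lactones and aryl acetates alone; the new carbinol centre is oxidised in the next step, so its configuration does not matter.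

Step 7
Reactants: 10 4-[(1R,2R,5R)-1-(1-hydroxyethyl)-6-oxo-3,7-dioxabicyclo[3.3.0]octan-2-yl]-2-methoxyphenyl acetate
Product: 11 4-[(1S,2R,5R)-1-acetyl-6-oxo-3,7-dioxabicyclo[3.3.0]octan-2-yl]-2-methoxyphenyl acetate
Conditions: Dess–Martin periodinane (1.5 equiv), NaHCO3, CH2Cl2, rt
Reagents that add atoms: none
Why: Dess–Martin oxidation of a secondary alcohol under buffered, non-basic conditions should leave the lactone α-carbon and the aryl acetate untouched.

Step 8
Reactants: 11 4-[(1S,2R,5R)-1-acetyl-6-oxo-3,7-dioxabicyclo[3.3.0]octan-2-yl]-2-methoxyphenyl acetate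
Product: 12 (1S,2R,5S)-2-(4-acetoxy-3-methoxyphenyl)-6-oxo-3,7-dioxabicyclo[3.3.0]octan-1-yl acetate
Conditions: mCPBA (3 equiv), Na2HPO4, CH2Cl2, 40 °C
Reagents that add atoms: mCPBA (3-chloroperoxybenzoic acid), OOC(=O)c1cccc(Cl)c1
Why: Baeyer–Villiger oxidation: the fully substituted bridgehead carbon should migrate in preference to methyl and with retention, so the acetyl group becomes the tertiary acetate with C1 unchanged.

Step 9
Reactants: 12 (1S,2R,5S)-2-(4-acetoxy-3-methoxyphenyl)-6-oxo-3,7-dioxabicyclo[3.3.0]octan-1-yl acetate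
Product: 13 (1S,2R,5S)-2-(4-acetoxy-3-methoxyphenyl)-6-hydroxy-3,7-dioxabicyclo[3.3.0]octan-1-yl acetate (both anomers)
Conditions: Sia2BH (disiamylborane, 2.5 equiv), THF, 0 °C to rt; then H2O
Reagents that add atoms: none
Why: Chemoselective partial reduction: disiamylborane reduces γ-lactones to lactols and should leave the alkyl and aryl acetates intact.

Step 10
Reactants: 13 (1S,2R,5S)-2-(4-acetoxy-3-methoxyphenyl)-6-hydroxy-3,7-dioxabicyclo[3.3.0]octan-1-yl acetate; 14 veratrole (1,2-dimethoxybenzene)
Product: 15 (1S,2R,5R,6S)-2-(4-acetoxy-3-methoxyphenyl)-6-(3,4-dimethoxyphenyl)-3,7-dioxabicyclo[3.3.0]octan-1-yl acetate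
Conditions: 14 (5 equiv), BF3·OEt2 (1.5 equiv), CH2Cl2, −40 to 0 °C
Reagents that add atoms: none
Why: Friedel–Crafts C-arylation of the lactol through its cyclic oxocarbenium ion: veratrole should react para to a methoxy group and on the convex face of the cis-fused bicycle, which places the new aryl group exo (C6, S), while the deactivated acetoxyaryl ether at C2 should not ionise.

Step 11
Reactants: 15 (1S,2R,5R,6S)-2-(4-acetoxy-3-methoxyphenyl)-6-(3,4-dimethoxyphenyl)-3,7-dioxabicyclo[3.3.0]octan-1-yl acetate
Product: 16 (1S,2R,5R,6S)-6-(3,4-dimethoxyphenyl)-2-(4-hydroxy-3-methoxyphenyl)-3,7-dioxabicyclo[3.3.0]octan-1-yl acetate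
Conditions: NH4OAc (8 equiv), MeOH–H2O (4:1), rt
Reagents that add atoms: none
Why: Chemoselective transesterification: an aryl acetate is cleaved far faster than a hindered tertiary alkyl acetate under these mild conditions.

**Compound list**

1 | dibenzyl malonate | O=C(CC(=O)OCc1ccccc1)OCc1ccccc1 | starting material
2 | dibenzyl 2-bromomalonate | O=C(OCc1ccccc1)C(Br)C(=O)OCc1ccccc1 | intermediate
3 | (E)-3-(4-acetoxy-3-methoxyphenyl)prop-2-enal | CC(=O)Oc1ccc(/C=C/C=O)cc1OC | starting material
4 | dibenzyl (2R,3S)-2-(4-acetoxy-3-methoxyphenyl)-3-formylcyclopropane-1,1-dicarboxylate | O=C[C@H]1[C@H](c2ccc(OC(C)=O)c(OC)c2)C1(C(=O)OCc3ccccc3)C(=O)OCc4ccccc4 | intermediate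
5 | dibenzyl (4R,5S)-5-(4-acetoxy-3-methoxyphenyl)-4-formyloxolane-3,3-dicarboxylate | O=C[C@H]1[C@@H](c2ccc(OC(C)=O)c(OC)c2)OCC1(C(=O)OCc3ccccc3)C(=O)OCc4ccccc4 | intermediate
6 | dibenzyl (4S,5R)-5-(4-acetoxy-3-methoxyphenyl)-4-formyl-4-(hydroxymethyl)oxolane-3,3-dicarboxylate | O=C[C@@]1(CO)[C@@H](c2ccc(OC(C)=O)c(OC)c2)OCC1(C(=O)OCc3ccccc3)C(=O)OCc4ccccc4 | intermediate
7 | benzyl (1S,2R,5R)-2-(4-acetoxy-3-methoxyphenyl)-1-formyl-6-oxo-3,7-dioxabicyclo[3.3.0]octane-5-carboxylate | O=C[C@@]12[C@@H](c3ccc(OC(C)=O)c(OC)c3)OC[C@]1(C(=O)OCc4ccccc4)C(=O)OC2 | intermediate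
8 | (1S,2R,5R)-2-(4-acetoxy-3-methoxyphenyl)-1-formyl-6-oxo-3,7-dioxabicyclo[3.3.0]octane-5-carboxylic acid | O=C[C@@]12[C@@H](c3ccc(OC(C)=O)c(OC)c3)OC[C@]1(C(=O)O)C(=O)OC2 | intermediate
9 | 4-[(1S,2R,5R)-1-formyl-6-oxo-3,7-dioxabicyclo[3.3.0]octan-2-yl]-2-methoxyphenyl acetate | O=C[C@@]12[C@@H](c3ccc(OC(C)=O)c(OC)c3)OC[C@@H]1C(=O)OC2 | intermediate
10 | 4-[(1R,2R,5R)-1-(1-hydroxyethyl)-6-oxo-3,7-dioxabicyclo[3.3.0]octan-2-yl]-2-methoxyphenyl acetate (both carbinol epimers) | CC(O)[C@@]12[C@@H](c3ccc(OC(C)=O)c(OC)c3)OC[C@@H]1C(=O)OC2 | intermediate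
11 | 4-[(1S,2R,5R)-1-acetyl-6-oxo-3,7-dioxabicyclo[3.3.0]octan-2-yl]-2-methoxyphenyl acetate | CC(=O)[C@@]12[C@@H](c3ccc(OC(C)=O)c(OC)c3)OC[C@@H]1C(=O)OC2 | intermediate
12 | (1S,2R,5S)-2-(4-acetoxy-3-methoxyphenyl)-6-oxo-3,7-dioxabicyclo[3.3.0]octan-1-yl acetate | CC(=O)O[C@@]12[C@@H](c3ccc(OC(C)=O)c(OC)c3)OC[C@@H]1C(=O)OC2 | intermediate
13 | (1S,2R,5S)-2-(4-acetoxy-3-methoxyphenyl)-6-hydroxy-3,7-dioxabicyclo[3.3.0]octan-1-yl acetate (both anomers) | CC(=O)O[C@@]12[C@@H](c3ccc(OC(C)=O)c(OC)c3)OC[C@@H]1C(O)OC2 | intermediate
14 | veratrole (1,2-dimethoxybenzene) | COc1ccccc1OC | starting material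
15 | (1S,2R,5R,6S)-2-(4-acetoxy-3-methoxyphenyl)-6-(3,4-dimethoxyphenyl)-3,7-dioxabicyclo[3.3.0]octan-1-yl acetate | CC(=O)O[C@@]12[C@@H](c3ccc(OC(C)=O)c(OC)c3)OC[C@@H]1[C@@H](c4ccc(OC)c(OC)c4)OC2 | intermediate
16 | (1S,2R,5R,6S)-6-(3,4-dimethoxyphenyl)-2-(4-hydroxy-3-methoxyphenyl)-3,7-dioxabicyclo[3.3.0]octan-1-yl acetate | CC(=O)O[C@@]12[C@@H](c3ccc(O)c(OC)c3)OC[C@@H]1[C@@H](c4ccc(OC)c(OC)c4)OC2 | target

**Step count and risks**

Total step count: 11. Longest linear sequence: 11 steps (1 to 16 through steps 1–11); 3 and 14 enter in steps 2 and 10.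

Step 3. The ring may open too slowly, because the benzylic carbon carries only a weakly donating aryl group and is flanked by the formyl-bearing carbon, or the Lewis acid may polarise the ring bond toward the formyl group. The fallback sets out from 4 and lowers the oxidation level of the competing acceptor. The formyl group is reduced with Zn(BH4)2 (Et2O, 0 °C) to dibenzyl 2-(4-acetoxy-3-methoxyphenyl)-3-(hydroxymethyl)cyclopropane-1,1-dicarboxylate F1, which is silylated at once (TESCl, imidazole) to its triethylsilyl ether F2 before it can lactonise. F2 has a single acceptor site and belongs to the substrate class of the closest precedents, and the same annulation with formaldehyde should give dibenzyl 5-(4-acetoxy-3-methoxyphenyl)-4-[(triethylsilyloxy)methyl]oxolane-3,3-dicarboxylate F3. The primary silyl ether of F3 is then oxidised directly under Swern conditions, without passing through the free alcohol, which returns to the route at 5.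

Step 10. The cyclic oxocarbenium ion may lose the C5 proton, and the enol ether so formed may expel the C1 acetate, which would aromatise ring B to a furan; attack on the concave face is the lesser risk. The fallback sets out from 13 and replaces the arene by a much stronger carbon nucleophile. The lactol is converted with benzenesulfinic acid and CaCl2 into (1S,2R,5S)-2-(4-acetoxy-3-methoxyphenyl)-6-(phenylsulfonyl)-3,7-dioxabicyclo[3.3.0]octan-1-yl acetate F4. F4 is treated with (3,4-dimethoxyphenyl)zinc bromide F5, made from commercial (3,4-dimethoxyphenyl)magnesium bromide and ZnBr2, in THF at low temperature. Displacement of the sulfinate on the convex face should outrun proton loss and is tolerated by both acetates; it returns to the route at 15.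

Step 8. Migration of the bridgehead carbon may be slow, because its neighbours carry oxygen and a carbonyl group, so that methyl migration or oxidation of the methoxyarene by the peracid competes. The fallback sets out from 9 and leaves out 10 and 11. The aldehyde is oxidised with NaClO2, NaH2PO4 and 2-methyl-2-butene to (1S,2R,5R)-2-(4-acetoxy-3-methoxyphenyl)-6-oxo-3,7-dioxabicyclo[3.3.0]octane-1-carboxylic acid F6. Oxidative decarboxylation of F6 with Pb(OAc)4 in benzene–acetic acid at 80 °C should install the acetate, the cis ring fusion allowing C–O bond formation on the convex face only; it returns to the route at 12.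

**Further compounds**

F1 | step 3 | dibenzyl 2-(4-acetoxy-3-methoxyphenyl)-3-(hydroxymethyl)cyclopropane-1,1-dicarboxylate (trans, configuration of 4) | OC[C@H]1[C@H](c2ccc(OC(C)=O)c(OC)c2)C1(C(=O)OCc3ccccc3)C(=O)OCc4ccccc4
F2 | step 3 | dibenzyl 2-(4-acetoxy-3-methoxyphenyl)-3-[(triethylsilyloxy)methyl]cyclopropane-1,1-dicarboxylate (trans, configuration of 4) | CC[Si](CC)(CC)OC[C@H]1[C@H](c2ccc(OC(C)=O)c(OC)c2)C1(C(=O)OCc3ccccc3)C(=O)OCc4ccccc4
F3 | step 3 | dibenzyl 5-(4-acetoxy-3-methoxyphenyl)-4-[(triethylsilyloxy)methyl]oxolane-3,3-dicarboxylate (4,5-cis, configuration of 5) | CC[Si](CC)(CC)OC[C@H]1[C@@H](c2ccc(OC(C)=O)c(OC)c2)OCC1(C(=O)OCc3ccccc3)C(=O)OCc4ccccc4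
F4 | step 10 | (1S,2R,5S)-2-(4-acetoxy-3-methoxyphenyl)-6-(phenylsulfonyl)-3,7-dioxabicyclo[3.3.0]octan-1-yl acetate (both C6 epimers) | CC(=O)O[C@@]12[C@@H](c3ccc(OC(C)=O)c(OC)c3)OC[C@@H]1C(S(=O)(=O)c4ccccc4)OC2
F5 | step 10 | (3,4-dimethoxyphenyl)zinc bromide | COc1ccc([Zn]Br)cc1OC
F6 | step 8 | (1S,2R,5R)-2-(4-acetoxy-3-methoxyphenyl)-6-oxo-3,7-dioxabicyclo[3.3.0]octane-1-carboxylic acid | OC(=O)[C@@]12[C@@H](c3ccc(OC(C)=O)c(OC)c3)OC[C@@H]1C(=O)OC2
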